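**Plan**

- Retrosynthesis: the C2–Br bond of ring A (next to the phenol OH) is cut first and the OH is masked as OMe. Then the O–C1' ether bond and the C2'–Br bond of ring B are cut together, and last the two C–Br bonds of a guaiacol-derived ring A.
- Enabling feature: ring B is a benzene carrying only the ether oxygen at C1' and a bromine at the neighbouring C2'. This is the pattern left when benzyne takes an oxygen nucleophile and a bromine electrophile across its triple bond.
- Forward order: guaiacol is dibrominated; its potassium aryloxide, benzyne and CBr4 are joined in one flask to give the 2-bromophenyl ether; BBr3 frees the phenol; the new OH steers the last bromine to its only free ortho carbon.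
- No ring is formed (both benzene rings are bought) and the target is achiral, so only regiochemistry has to be controlled.

Key step: step 2

Remark on the chemistry: locants follow the target SMILES. Ring A is the phenol ring with C1 (OH), C2, C3 and C5 (Br), C4 (H) and C6 (O–aryl). Ring B has C1' (O) and C2' (Br).

**Route**

Step 1
Reactants: 1 guaiacol (2-methoxyphenol)
Product: 2 2,4-dibromo-6-methoxyphenol
Conditions: Br2 (2.05 equiv), AcOH, 15 °C → rt
Reagents that add atoms: bromine, BrBr
Why: Electrophilic aromatic bromination in which the free hydroxyl group, the stronger donor, should send the two bromines to its para and its free ortho carbon, the remaining carbons being meta to OH and untouched at this stoichiometry.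

Step 2
Reactants: 2 2,4-dibromo-6-methoxyphenol; 3 2-(trimethylsilyl)phenyl trifluoromethanesulfonate; 4 tetrabromomethane
Product: 8 1,5-dibromo-2-(2-bromophenoxy)-3-methoxybenzene, via potassium aryloxide 5 (not isolated), via benzyne 6 (not isolated), via ortho-aryloxyphenyl anion 7 (not isolated)
Conditions: KH (1.0 equiv), THF, 0 °C → rt; then CBr4 (3 equiv), KF (3 equiv), 18-crown-6 (3 equiv), 3 (1.5 equiv, added over 4 h), THF, 0 °C → rt, dark; H2O quench
Reagents that add atoms: none
Why: Proposed new method: fluoride from KF/18-crown-6 attacks silicon of 3 and triflate leaves to give benzyne 6; aryloxide 5 adds through oxygen, and anion 7 takes Br+ from CBr4 by halophilic attack with loss of tribromomethanide, so the O–C1' and C2'–Br bonds form on the two carbons of the former triple bond. The closest known reaction types are the fluoride-induced O-arylation of phenols by silylaryl triflates and three-component aryne couplings in which a heteroatom nucleophile adds and the aryl anion is halogenated by a polyhalomethane; the new element is an aryloxide as the first component. No ring is closed and no stereocentre is formed. Benzyne is symmetric, so there is no regiochemical question, and the ortho relationship of O and Br follows from the triple bond. The step needs bromine transfer to outrun protonation of 7, which the fully deprotonated aryloxide, THF in place of the more acidic acetonitrile and a threefold excess of CBr4 should secure, while slow addition of 3 keeps benzyne scarce so that 7 and tribromomethanide do not add to a second aryne. The aryloxide has Br at both C2 and C4 and OMe at C6, so it cannot be C-brominated and any O- or ipso-bromination by CBr4 is reversible; with no transition metal present the aryl bromides should stay intact.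

Step 3
Reactants: 8 1,5-dibromo-2-(2-bromophenoxy)-3-methoxybenzene
Product: 10 3,5-dibromo-2-(2-bromophenoxy)phenol, via aryloxydibromoborane 9 (not isolated)
Conditions: BBr3 (2.5 equiv), CH2Cl2, −78 °C → rt; H2O, 0 °C
Reagents that add atoms: none
Why: Lewis-acid ether cleavage in which BBr3 binds the methoxy oxygen and bromide removes the methyl group by SN2, whereas the diaryl ether offers no sp3 carbon for attack and the aryl bromides are inert.

Step 4
Reactants: 10 3,5-dibromo-2-(2-bromophenoxy)phenol
Product: 11 2,3,5-tribromo-6-(2-bromophenoxy)phenol (target)
Conditions: tBuNH2 (2.1 equiv), Br2 (1.0 equiv), toluene, −30 °C; then 10 in CH2Cl2, −78 °C → rt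
Reagents that add atoms: bromine, BrBr
Why: Amine-mediated ortho-selective phenol bromination, in which N-bromo-tert-butylamine formed in the flask is hydrogen-bonded to the phenol and should deliver bromine to the only free ortho carbon, the para carbon being shielded between two bromines and ring B being far less nucleophilic than the phenol ring.

**Compound list**

1 | guaiacol (2-methoxyphenol) | COc1ccccc1O | starting material
2 | 2,4-dibromo-6-methoxyphenol | COc1cc(Br)cc(Br)c1O | intermediate
3 | 2-(trimethylsilyl)phenyl trifluoromethanesulfonate | C[Si](C)(C)c1ccccc1OS(=O)(=O)C(F)(F)F | starting material
4 | tetrabromomethane | BrC(Br)(Br)Br | starting material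
5 | potassium 2,4-dibromo-6-methoxyphenoxide | [K+].COc1cc(Br)cc(Br)c1[O-] | intermediate (not isolated)
6 | benzyne (1,2-didehydrobenzene) | C1#CC=CC=C1 | intermediate (not isolated)
7 | [2-(2,4-dibromo-6-methoxyphenoxy)phenyl]potassium (ortho-aryloxyphenyl anion) | [K+].COc1cc(Br)cc(Br)c1Oc1cccc[c-]1 | intermediate (not isolated)
8 | 1,5-dibromo-2-(2-bromophenoxy)-3-methoxybenzene | COc1cc(Br)cc(Br)c1Oc1ccccc1Br | intermediate
9 | dibromo[3,5-dibromo-2-(2-bromophenoxy)phenoxy]borane | BrB(Br)Oc1cc(Br)cc(Br)c1Oc1ccccc1Br | intermediate (not isolated)
10 | 3,5-dibromo-2-(2-bromophenoxy)phenol | Oc1cc(Br)cc(Br)c1Oc1ccccc1Br | intermediate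
11 | 2,3,5-tribromo-6-(2-bromophenoxy)phenol | Oc1c(Br)c(Br)cc(Br)c1Oc1ccccc1Br | target

**Count**

Total steps: 4. Longest linear sequence: 4 steps (1 → 2 → 8 → 10 → 11).

**Steps most likely to fail**

Step 2 (Proposed new method). The risk is that anion 7 is protonated (by traces of water, by the solvent or by phenol that was not deprotonated) faster than it takes bromine, so that the ether forms without the ring-B bromine. A second risk is that tribromomethanide adds to benzyne and uses it up in a chain. The fallback uses known chemistry, the metal-free O-arylation of a phenol by a diaryliodonium salt, and sets out from compound 2. Commercial 1-bromo-2-iodobenzene is oxidised with mCPBA and TsOH·H2O in MeCN, and the hydroxy(tosyloxy)iodoarene is condensed in the same pot with 1,3,5-trimethoxybenzene to give (2-bromophenyl)(2,4,6-trimethoxyphenyl)iodonium 4-methylbenzenesulfonate F1. Phenol 2 is then treated with F1 and K2CO3 in toluene at 50–60 °C. The aryloxide should bind at iodine and receive the electron-poorer, ortho-substituted 2-bromophenyl group by ligand coupling, while the trimethoxyphenyl group leaves as its iodide. This gives compound 8 directly, where the route is rejoined.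

Step 4. The risk is poor ortho/para selectivity: bromination at C4, the carbon para to OH between the two bromines, may compete with or follow the ortho attack and lead to overbromination. The fallback places the third ring-A bromine before the ether is made, so that no late regiochemical decision remains. It sets out from compounds 3 and 4 and uses commercial 3-bromo-2-methoxyphenol as the ring-A component in place of 1. With Br2 (2 equiv) in AcOH this phenol should be brominated para and ortho to its hydroxyl group to give 3,4,6-tribromo-2-methoxyphenol F2. The potassium salt of F2 is taken through the conditions of step 2 with 3 and 4 to give 1,2,5-tribromo-4-(2-bromophenoxy)-3-methoxybenzene F3. Demethylation of F3 with BBr3 as in step 3 should deliver target 11 directly, where the fallback ends.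

Step 1. The risk is attack at the carbon para to the methoxy group or a third bromination, giving regioisomeric or overbrominated phenols that are hard to separate. The fallback splits the double bromination into two separately directed events and sets out from compound 1. Para-selective monobromination with tetrabutylammonium tribromide in CH2Cl2/MeOH should give 4-bromo-2-methoxyphenol F4 (also commercial). NBS with catalytic diisopropylamine in CH2Cl2 then delivers the second bromine through a hydrogen-bonded N-bromoamine only to the carbon ortho to OH. This gives compound 2, where the route is rejoined.

**Further compounds**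

F1 | step 2 | (2-bromophenyl)(2,4,6-trimethoxyphenyl)iodonium 4-methylbenzenesulfonate | COc1cc(OC)c([I+]c2ccccc2Br)c(OC)c1.Cc1ccc(cc1)S(=O)(=O)[O-]
F2 | step 4 | 3,4,6-tribromo-2-methoxyphenol | COc1c(O)c(Br)cc(Br)c1Br
F3 | step 4 | 1,2,5-tribromo-4-(2-bromophenoxy)-3-methoxybenzene | COc1c(Oc2ccccc2Br)c(Br)cc(Br)c1Br
F4 | step 1 | 4-bromo-2-methoxyphenol | COc1cc(Br)ccc1O
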